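## Retrosynthetic overview
- **Feature (ent-kaurane numbering).** The lactone carbonyl C7 is an exocyclic carboxyl carbon on ring C carbon C8, next to C9. Its ester oxygen sits on C20 at the adjacent C10. This is read as a C8 ketene caught by the C20 hydroxyl, that is, as the Wolff contraction of a cycloheptanone (C7 ketone on C9, diazo group on C8). That step forms ring C (C8–C9) and lactone ring B (O–C7) together.
- **Ring D is closed last.** Dieckmann closure joins C8 to C15 of the methyl propanoate arm on C13, followed by exo hydroxylation of the C15–C16 enolate and desilylation.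
- **Origin of the diazo ketone.** It comes from a C7=C8 cycloheptene by way of the diol, the 1,2-dione and the C8 monotosylhydrazone. The C9–C10 bond and both of its stereocentres come from a Claisen rearrangement of the C20 enol ether of an (8S,13R)-cycloheptenol.
- **Origin of the rings.** Ring A comes from 4,4-dimethylcyclohexadienone by asymmetric vinylation at C5. It keeps its C2–C3 alkene throughout, so C1 has no enolisable neighbour once C10 is quaternary. The seven-membered ring comes from cyclohepta-2,6-dienone by asymmetric Michael addition at C13 and reagent-controlled reduction at C8.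
- **Ring order.** Ring A and the seven-membered carbocycle are bought rings, then rings C and B form together, then ring D.

Key step: step 18

Remark on numbering: locants are ent-kaurane locants. α is the face of ring A that carries C20 and C6; β is the face of H-5, H-9 and the C13 arm.

Remark on C16: it is formed as a mixture of epimers in step 9 and stays so until step 19 makes it an enolate carbon. The SMILES of 15 to 26 leave it open.

## Route

Step 1
Reactants: 1 4,4-dimethylcyclohex-2-en-1-one
Product: 2 4,4-dimethylcyclohexa-2,5-dien-1-one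
Conditions: DDQ (1.3 equiv), 1,4-dioxane, reflux
Reagents that add atoms: none
Why: DDQ dehydrogenation of a cyclohexenone through its dienol is standard, and the quaternary C4 prevents aromatisation to a phenol.

Step 2
Reactants: 2 4,4-dimethylcyclohexa-2,5-dien-1-one; 3 potassium vinyltrifluoroborate
Product: 4 (5R)-5-ethenyl-4,4-dimethylcyclohex-2-en-1-one
Conditions: [Rh(cod)2]BF4 (3 mol %), (R)-BINAP (3.5 mol %), Et3N, toluene/H2O, 25–40 °C; 2 in twofold excess
Reagents that add atoms: potassium vinyltrifluoroborate (3), C=C[B-](F)(F)F.[K+]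
Why: This is a rhodium-catalysed asymmetric 1,4-addition (Hayashi–Miyaura type) of an alkenyltrifluoroborate to a 4,4-disubstituted cyclohexadienone; by analogy with cyclohexenone the (R)-BINAP catalyst should deliver vinyl to the α face and set C5, the excess of 2 holds back a second addition, and the untouched alkene is the C2–C3 alkene of the target.

Step 3
Reactants: 4 (5R)-5-ethenyl-4,4-dimethylcyclohex-2-en-1-one
Product: 6 (5S)-5-(hydroxymethyl)-4,4-dimethylcyclohex-2-en-1-one, via C6 aldehyde 5 (not isolated)
Conditions: O3, CH2Cl2/MeOH, −78 °C (Sudan red 7B end point); Me2S, −78 to 0 °C; then NaBH4, −78 °C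
Reagents that add atoms: ozone, [O-][O+]=O
Why: In this ozonolysis with reductive work-up, ozone cleaves the electron-rich vinyl group well before the electron-poor, neopentyl-flanked enone, and NaBH4 at −78 °C reduces the aldehyde chemoselectively before C5 (alpha to CHO) can epimerise.

Step 4
Reactants: 6 (5S)-5-(hydroxymethyl)-4,4-dimethylcyclohex-2-en-1-one
Product: 7 (5S)-5-[(tert-butyldiphenylsilyl)oxymethyl]-4,4-dimethylcyclohex-2-en-1-one
Conditions: TBDPSCl, imidazole, CH2Cl2/DMF, 20 °C
Reagents that add atoms: tert-butyldiphenylsilyl chloride, CC(C)(C)[Si](Cl)(c1ccccc1)c1ccccc1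
Why: Standard silylation of a primary alcohol; TBDPS is chosen so that a TBS ether on C20 can later be removed selectively.

Step 5
Reactants: 7 (5S)-5-[(tert-butyldiphenylsilyl)oxymethyl]-4,4-dimethylcyclohex-2-en-1-one; 8 ethyl formate
Product: 9 (5R,6Z)-5-[(tert-butyldiphenylsilyl)oxymethyl]-6-(hydroxymethylidene)-4,4-dimethylcyclohex-2-en-1-one
Conditions: NaH, HCO2Et, cat. EtOH, THF, 0 to 20 °C; dilute HCl quench
Reagents that add atoms: ethyl formate (8), CCOC=O
Why: This crossed Claisen formylation can only occur at C10, because C2 is vinylic and C10H2 is the sole enolisable position, and the product rests as the chelated Z enol that carries C20.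

Step 6
Reactants: 10 cycloheptanone
Product: 11 cyclohepta-2,6-dien-1-one
Conditions: IBX (3 equiv), DMSO, 75–80 °C
Reagents that add atoms: none
Why: IBX dehydrogenation of ketones can be stopped at the cross-conjugated dienone through the amount of oxidant and the temperature.

Step 7
Reactants: 11 cyclohepta-2,6-dien-1-one; 12 dimethyl methylmalonate
Product: 13 dimethyl 2-methyl-2-[(1R)-3-oxocyclohept-4-en-1-yl]propanedioate
Conditions: LiAl((R)-BINOLate)2 (10 mol %), KOtBu (9 mol %), 4 Å MS, THF, 20 °C; 11 in excess
Reagents that add atoms: dimethyl methylmalonate (12), COC(=O)C(C)C(=O)OC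
Why: This is a catalytic asymmetric Michael addition of a malonate to a cyclic enone; the two enone halves of 11 are equivalent, so the catalyst only chooses the face, which should set C13 as (R) by analogy with cyclohexenone and cycloheptenone, and the excess of 11 suppresses a second addition.

Step 8
Reactants: 13 dimethyl 2-methyl-2-[(1R)-3-oxocyclohept-4-en-1-yl]propanedioate
Product: 14 dimethyl 2-[(1R,3S)-3-hydroxycyclohept-4-en-1-yl]-2-methylpropanedioate
Conditions: (R)-2-methyl-CBS-oxazaborolidine (20 mol %), catecholborane, toluene, −78 °C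
Reagents that add atoms: none
Why: In this Corey–Bakshi–Shibata reduction the oxazaborolidine treats the alkenyl side (C7) as the large and C14H2 as the small group, so the (R)-catalyst should give the (8S)-alcohol trans to the C13 arm, while any cis isomer lactonises onto the malonate and is removed.

Step 9
Reactants: 14 dimethyl 2-[(1R,3S)-3-hydroxycyclohept-4-en-1-yl]-2-methylpropanedioate
Product: 15 methyl 2-[(1R,3S)-3-hydroxycyclohept-4-en-1-yl]propanoate (C16 epimers)
Conditions: LiCl, H2O, DMSO, 150 °C
Reagents that add atoms: none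
Why: Krapcho dealkoxycarbonylation trims the malonate to the propanoate arm; it is run after the reduction so that neither retro-Michael cleavage nor transannular Michael addition of the C16 carbanion can occur, and the trans alcohol cannot lactonise.

Step 10
Reactants: 9 (5R,6Z)-5-[(tert-butyldiphenylsilyl)oxymethyl]-6-(hydroxymethylidene)-4,4-dimethylcyclohex-2-en-1-one; 15 methyl 2-[(1R,3S)-3-hydroxycyclohept-4-en-1-yl]propanoate
Product: 16 (E)-C20 enol ether joining C20 of ring A to O–C8 of the (8S,13R)-cycloheptenyl unit
Conditions: PPTS (10 mol %), benzene, reflux, 4 Å MS in a Soxhlet thimble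
Reagents that add atoms: none
Why: This acid-catalysed vinylogous esterification (addition–elimination at C20 with removal of water) leaves the C8–O bond intact, so the carbinol configuration is retained.

Step 11
Reactants: 16 (E)-C20 enol ether
Product: 17 (5R,9R,10S,13R)-C10 aldehyde with the C9–C10 bond formed and a C7=C8 alkene in the seven-membered ring
Conditions: o-xylene (degassed, base-washed glass), BHT, 155–165 °C, sealed tube
Reagents that add atoms: none
Why: In this aliphatic Claisen rearrangement of a 2-(allyloxymethylene) ketone the C8–O bond is exchanged suprafacially for the C9–C10 bond on the α face of the seven-membered ring (C9 fixed by C8, hence trans to the C13 arm), while C10 is attacked on its β face, anti to the C6 side chain held pseudoaxial by allylic strain with C10=C20, which leaves C20 cis to C6.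

Step 12
Reactants: 17 C10 aldehyde
Product: 18 (5R,9R,10S,13R)-C20 primary alcohol
Conditions: LiAlH(OtBu)3 (1.2 equiv), THF, −78 to −20 °C; Rochelle salt work-up
Reagents that add atoms: none
Why: This is a chemoselective hydride reduction, because the bulky reagent reduces the aldehyde far faster than the C1 enone next to quaternary C10 or the ester, and the non-nucleophilic medium avoids deformylation of the non-enolisable 1,3-dicarbonyl unit.

Step 13
Reactants: 18 C20 primary alcohol
Product: 19 C20 tert-butyldimethylsilyl ether
Conditions: TBSOTf, 2,6-lutidine, CH2Cl2, −78 to 0 °C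
Reagents that add atoms: tert-butyldimethylsilyl triflate, CC(C)(C)[Si](C)(C)OS(=O)(=O)C(F)(F)F
Why: Silylation with the triflate overcomes the neopentyl hindrance at C20 and shields the hydroxyl from oxidation and hemiketal formation in steps 14 and 15.

Step 14
Reactants: 19 C20 tert-butyldimethylsilyl ether
Product: 20 (7S,8R)-7β,8β-diol
Conditions: OsO4 (5 mol %), NMO, acetone/H2O, 20 °C
Reagents that add atoms: N-methylmorpholine N-oxide, C[N+]1([O-])CCOCC1; water, O
Why: Upjohn dihydroxylation takes the only electron-rich alkene (C7=C8) rather than the electron-poor, neopentyl C2=C3 enone; syn addition anti to the C10 substituent is expected, and both new carbinol centres are erased in step 15.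

Step 15
Reactants: 20 7β,8β-diol
Product: 21 (5R,9S,10R,13R)-cycloheptane-7,8-dione
Conditions: IBX (3 equiv), DMSO, 20–35 °C
Reagents that add atoms: none
Why: IBX oxidises 1,2-diols to 1,2-diketones without C–C cleavage, tolerates TBS and TBDPS ethers, and does not dehydrogenate ketones at this temperature.

Step 16
Reactants: 21 cycloheptane-7,8-dione
Product: 22 C20 hydroxy 7,8-dione (may rest as its C7 hemiketal)
Conditions: HF·pyridine, pyridine, THF, 0 to 20 °C
Reagents that add atoms: none
Why: Acidic fluoride desilylation is much faster for TBS than for TBDPS ethers, and it is done here, before the acid-sensitive diazo group exists.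

Step 17
Reactants: 22 C20 hydroxy 7,8-dione
Product: 24 (5R,9S,10R,13R)-8-diazo-7-ketone with free C20 hydroxyl, via C8 monotosylhydrazone 23 (not isolated)
Conditions: TsNHNH2 (1.05 equiv), THF, 0 to 20 °C; then Et3N, CH2Cl2, 20 °C
Reagents that add atoms: 4-methylbenzenesulfonohydrazide, Cc1ccc(cc1)S(=O)(=O)NN
Why: Condensation should occur at the less hindered C8 carbonyl (C7 is screened by C9 and C10, and C1 is a hindered enone), and base-induced loss of sulfinate from the α-keto tosylhydrazone (Bamford–Stevens type route to α-diazo ketones) installs the diazo group without enolate chemistry.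

Step 18
Reactants: 24 8-diazo-7-ketone with free C20 hydroxyl
Product: 26 (5R,8S,9R,10S,13R)-cis-fused 7,20-lactone on ring C with C8–H and the C13 propanoate arm, via C8 ketene 25 (not isolated)
Conditions: violet-blue LEDs (420–450 nm), dry toluene (0.005 M), argon, 20 °C, no metal
Reagents that add atoms: none
Why: Irradiation into the long-wavelength band of the diazo ketone, beyond any absorption of the ring A enone, expels N2 from the s-Z geometry that the ring enforces, so C9 shifts from C7 to C8 in concert with N2 loss and with retention at C9 (photochemical Wolff rearrangement; ring contraction of 2-diazocycloalkanones and capture of the ketene by a tethered alcohol are the closest known cases). Ring C is closed by this 1,2-shift (seven- to six-membered contraction, C8–C9 formed) and not by a cyclisation. Ring B is closed when the C20 hydroxyl adds in the ketene plane to the sp carbon C7, a 6-exo-dig attack counted on the C7=O bond, giving the lactone enol, which tautomerises. The only new stereocentre, C8, is set in that ketonisation: protonation on the β face, away from the C10 substituent on C9, should give the cis-fused lactone as in kinetic ketonisation of ring-fusion enols, and either epimer serves because C8 is enolised again in step 19. The step needs the rearrangement to beat 1,2-hydride shift from C14, O–H insertion and ketene dimerisation; metal-free irradiation of an s-Z locked diazo ketone favours the concerted path, high dilution and the closeness of C20–OH to C7 favour internal capture, and C6–OH is silylated so only one hydroxyl competes. C5, C9, C10 and C13 are not touched.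

Step 19
Reactants: 26 cis-fused 7,20-lactone with the C13 propanoate arm
Product: 28 (5R,8S,9S,10S,13R,16S)-6-O-TBDPS ether of the target, via potassium C15–C16 enolate 27 (not isolated)
Conditions: KN(SiMe3)2 (2.5 equiv), THF, −78 to −20 °C; then 2-(phenylsulfonyl)-3-phenyloxaziridine, −78 °C; aq. NH4Cl
Reagents that add atoms: 2-(phenylsulfonyl)-3-phenyloxaziridine, O=S(=O)(c1ccccc1)N1OC1c1ccccc1
Why: In this Dieckmann condensation followed by Davis oxidation C1 cannot enolise; the δ-lactone is markedly more acidic than the acyclic ester, so the first equivalent of base sits on C8; the β-oriented C13 arm can only reach the β face of C8 and thereby sets the quaternary centre; the alternative attack of C16 on C7 gives a product that cannot be deprotonated and reverts; the second equivalent of base drains the product as its C15–C16 enolate; and the oxaziridine attacks that enolate from the exo face (the side of the C14 bridge), placing OH exo and CH3 endo as in the target.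

Step 20
Reactants: 28 6-O-TBDPS ether of the target
Product: 29 CNP0530135.1 (5R,8S,9S,10S,13R,16S)
Conditions: HF·pyridine, THF, 0 to 20 °C
Reagents that add atoms: none
Why: Desilylation under mildly acidic fluoride conditions spares the β-keto lactone (prone to retro-Claisen cleavage), the tertiary α-ketol and the enone.

## Compound list
1 | 4,4-dimethylcyclohex-2-en-1-one | CC1(C)CCC(=O)C=C1 | starting material
2 | 4,4-dimethylcyclohexa-2,5-dien-1-one | CC1(C)C=CC(=O)C=C1 | intermediate
3 | potassium vinyltrifluoroborate | C=C[B-](F)(F)F.[K+] | starting material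
4 | (5R)-5-ethenyl-4,4-dimethylcyclohex-2-en-1-one | CC1(C)C=CC(=O)C[C@@H]1C=C | intermediate
5 | (1S)-2,2-dimethyl-5-oxocyclohex-3-ene-1-carbaldehyde (C6 aldehyde, not isolated) | CC1(C)C=CC(=O)C[C@@H]1C=O | intermediate
6 | (5S)-5-(hydroxymethyl)-4,4-dimethylcyclohex-2-en-1-one | CC1(C)C=CC(=O)C[C@@H]1CO | intermediate
7 | (5S)-5-[(tert-butyldiphenylsilyl)oxymethyl]-4,4-dimethylcyclohex-2-en-1-one | CC1(C)C=CC(=O)C[C@@H]1CO[Si](c2ccccc2)(c2ccccc2)C(C)(C)C | intermediate
8 | ethyl formate | CCOC=O | starting material
9 | (5R,6Z)-5-[(tert-butyldiphenylsilyl)oxymethyl]-6-(hydroxymethylidene)-4,4-dimethylcyclohex-2-en-1-one | CC1(C)C=CC(=O)/C(=C\O)[C@@H]1CO[Si](c2ccccc2)(c2ccccc2)C(C)(C)C | intermediate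
10 | cycloheptanone | O=C1CCCCCC1 | starting material
11 | cyclohepta-2,6-dien-1-one | O=C1C=CCCC=C1 | intermediate
12 | dimethyl methylmalonate | COC(=O)C(C)C(=O)OC | starting material
13 | dimethyl 2-methyl-2-[(1R)-3-oxocyclohept-4-en-1-yl]propanedioate | O=C1C=CCC[C@@H](C(C)(C(=O)OC)C(=O)OC)C1 | intermediate
14 | dimethyl 2-[(1R,3S)-3-hydroxycyclohept-4-en-1-yl]-2-methylpropanedioate | O[C@@H]1C=CCC[C@@H](C(C)(C(=O)OC)C(=O)OC)C1 | intermediate
15 | methyl 2-[(1R,3S)-3-hydroxycyclohept-4-en-1-yl]propanoate (C16 epimers) | O[C@@H]1C=CCC[C@@H](C(C)C(=O)OC)C1 | intermediate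
16 | (5R,6E)-enol ether of 9 with the (8S,13R)-cycloheptenol 15 (C20–O–C8) | CC1(C)C=CC(=O)/C(=C/O[C@@H]2C=CCC[C@@H](C(C)C(=O)OC)C2)[C@@H]1CO[Si](c3ccccc3)(c3ccccc3)C(C)(C)C | intermediate
17 | (5R,9R,10S,13R)-Claisen product: C10 bears CHO (C20, α) and the cyclohept-7-enyl unit through C9 | CC1(C)C=CC(=O)[C@@](C=O)([C@H]2C=CC[C@H](C(C)C(=O)OC)CC2)[C@@H]1CO[Si](c3ccccc3)(c3ccccc3)C(C)(C)C | intermediate
18 | (5R,9R,10S,13R)-C20 alcohol | CC1(C)C=CC(=O)[C@@](CO)([C@H]2C=CC[C@H](C(C)C(=O)OC)CC2)[C@@H]1CO[Si](c3ccccc3)(c3ccccc3)C(C)(C)C | intermediate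
19 | (5R,9R,10S,13R)-C20 TBS ether | CC1(C)C=CC(=O)[C@@](CO[Si](C)(C)C(C)(C)C)([C@H]2C=CC[C@H](C(C)C(=O)OC)CC2)[C@@H]1CO[Si](c3ccccc3)(c3ccccc3)C(C)(C)C | intermediate
20 | (5R,7S,8R,9S,10R,13R)-7β,8β-diol | CC1(C)C=CC(=O)[C@@](CO[Si](C)(C)C(C)(C)C)([C@H]2[C@H](O)[C@H](O)C[C@H](C(C)C(=O)OC)CC2)[C@@H]1CO[Si](c3ccccc3)(c3ccccc3)C(C)(C)C | intermediate
21 | (5R,9S,10R,13R)-7,8-dione with C20 OTBS | CC1(C)C=CC(=O)[C@@](CO[Si](C)(C)C(C)(C)C)([C@H]2C(=O)C(=O)C[C@H](C(C)C(=O)OC)CC2)[C@@H]1CO[Si](c3ccccc3)(c3ccccc3)C(C)(C)C | intermediate
22 | (5R,9S,10R,13R)-7,8-dione with free C20 OH | CC1(C)C=CC(=O)[C@@](CO)([C@H]2C(=O)C(=O)C[C@H](C(C)C(=O)OC)CC2)[C@@H]1CO[Si](c3ccccc3)(c3ccccc3)C(C)(C)C | intermediate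
23 | C8 monotosylhydrazone of 22 (not isolated) | CC1(C)C=CC(=O)[C@@](CO)([C@H]2C(=O)C(=NNS(=O)(=O)c3ccc(C)cc3)C[C@H](C(C)C(=O)OC)CC2)[C@@H]1CO[Si](c4ccccc4)(c4ccccc4)C(C)(C)C | intermediate
24 | (5R,9S,10R,13R)-8-diazo-7-ketone, Wolff precursor | CC1(C)C=CC(=O)[C@@](CO)([C@H]2C(=O)C(=[N+]=[N-])C[C@H](C(C)C(=O)OC)CC2)[C@@H]1CO[Si](c3ccccc3)(c3ccccc3)C(C)(C)C | intermediate
25 | C8 ketene on the contracted ring C (not isolated) | CC1(C)C=CC(=O)[C@@](CO)([C@H]2C(=C=O)C[C@H](C(C)C(=O)OC)CC2)[C@@H]1CO[Si](c3ccccc3)(c3ccccc3)C(C)(C)C | intermediate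
26 | (5R,8S,9R,10S,13R)-cis-fused 7,20-lactone, Wolff product | CC1(C)C=CC(=O)[C@]2(COC(=O)[C@H]3C[C@@H](CC[C@H]32)C(C)C(=O)OC)[C@@H]1CO[Si](c4ccccc4)(c4ccccc4)C(C)(C)C | intermediate
27 | potassium C15–C16 enolate of the ring D ketone (not isolated) | CC1(C)C=CC(=O)[C@]2(COC(=O)[C@@]34C[C@@H](CC[C@H]32)C(C)=C4[O-])[C@@H]1CO[Si](c5ccccc5)(c5ccccc5)C(C)(C)C.[K+] | intermediate
28 | (5R,8S,9S,10S,13R,16S)-6-O-TBDPS ether of the target | CC1(C)C=CC(=O)[C@]2(COC(=O)[C@@]34C[C@@H](CC[C@H]32)[C@](C)(O)C4=O)[C@@H]1CO[Si](c5ccccc5)(c5ccccc5)C(C)(C)C | intermediate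
29 | CNP0530135.1 | CC1(C)C=CC(=O)[C@]2(COC(=O)[C@@]34C[C@@H](CC[C@H]32)[C@](C)(O)C4=O)[C@@H]1CO | target

## Step count and risks
Total step count: 20. Longest linear sequence: 16 (steps 1–5 and 10–20).

**Step 18 (Wolff contraction with internal capture).**
- Risk: 1,2-hydride shift from C14, insertion of the carbene into the C20 O–H bond, or dimerisation of the ketene may outrun the concerted shift and the capture by the neopentyl hydroxyl.
- Fallback: ring contraction and lactonisation are separated. It sets out from dione 21, where C20 is still silylated. TsNHNH2 gives the silyl-protected C8 monotosylhydrazone F1, and Et3N gives the silyl-protected diazo ketone F2.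
- Irradiation in methanol follows. No internal O–H is present there, and a large excess of external nucleophile intercepts the ketene at once. This gives the ring-contracted C7 methyl ester F3.
- HF·pyridine frees the C20 hydroxy diester F4. Transesterification (cat. DBU, toluene, removal of methanol) closes the six-membered lactone and returns to the route at 26.

**Step 11 (Claisen rearrangement).**
- Risk: the crowded transition state, with quaternary C10 next to C5 and C4, may need temperatures at which the enol ether ionises or eliminates to a cycloheptadiene. Facial selectivity at C10 may also erode.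
- Fallback: the pericyclic step is replaced by a metal-mediated oxygen-to-carbon allyl transfer. It sets out from 16. Pd(PPh3)4 (zerovalent palladium) in THF at 25–60 °C ionises the allylic C8–O bond with inversion, giving a π-allyl complex and the stabilised C10 enolate of the 2-formyl enone.
- The enolate attacks anti to the metal, so the net result is retention and the same face of the seven-membered ring as in the rearrangement. Attack should favour the C9 terminus, flanked by unbranched C11H2, over C8. The sequence returns to the route at 17 and makes no new compound (F0).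

**Step 19 (Dieckmann closure and hydroxylation).**
- Risk: acylation at the hindered C8 may be reversed by the liberated methoxide (retro-Claisen opening), or deprotonation of the ester arm may stall the condensation.
- Fallback: the equilibrium condensation is replaced by an irreversible acylation. It sets out from 26. Me3SnOH (1,2-dichloroethane, 80 °C) hydrolyses the methyl ester to the C15 carboxylic acid F5. MeNHOMe·HCl with EDC and iPr2NEt gives the C15 N-methoxy-N-methylamide F6, whose C16–H is far less acidic than the lactone C8–H.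
- LiN(SiMe3)2 (THF, −78 to 0 °C) forms only the C8 enolate. This adds to the amide to give a chelated tetrahedral intermediate that releases no alkoxide, and work-up gives the ring D closed 16-H 15-ketone F7.
- Separate enolisation with KN(SiMe3)2 and oxidation with 2-(phenylsulfonyl)-3-phenyloxaziridine returns to the route at 28.

## Further compounds
F0 | step 11 | none | none
F1 | step 18 | C8 monotosylhydrazone of dione 21 (C20 OTBS) | CC1(C)C=CC(=O)[C@@](CO[Si](C)(C)C(C)(C)C)([C@H]2C(=O)C(=NNS(=O)(=O)c3ccc(C)cc3)C[C@H](C(C)C(=O)OC)CC2)[C@@H]1CO[Si](c4ccccc4)(c4ccccc4)C(C)(C)C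
F2 | step 18 | 8-diazo-7-ketone with C20 OTBS | CC1(C)C=CC(=O)[C@@](CO[Si](C)(C)C(C)(C)C)([C@H]2C(=O)C(=[N+]=[N-])C[C@H](C(C)C(=O)OC)CC2)[C@@H]1CO[Si](c3ccccc3)(c3ccccc3)C(C)(C)C
F3 | step 18 | ring-contracted C7 methyl ester with C20 OTBS (C8 epimers) | CC1(C)C=CC(=O)[C@@](CO[Si](C)(C)C(C)(C)C)([C@H]2C(C(=O)OC)C[C@H](C(C)C(=O)OC)CC2)[C@@H]1CO[Si](c3ccccc3)(c3ccccc3)C(C)(C)C
F4 | step 18 | C20 hydroxy diester (C8 epimers) | CC1(C)C=CC(=O)[C@@](CO)([C@H]2C(C(=O)OC)C[C@H](C(C)C(=O)OC)CC2)[C@@H]1CO[Si](c3ccccc3)(c3ccccc3)C(C)(C)C
F5 | step 19 | C15 carboxylic acid of lactone 26 | CC1(C)C=CC(=O)[C@]2(COC(=O)[C@H]3C[C@@H](CC[C@H]32)C(C)C(=O)O)[C@@H]1CO[Si](c4ccccc4)(c4ccccc4)C(C)(C)C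
F6 | step 19 | C15 N-methoxy-N-methylamide of lactone 26 | CC1(C)C=CC(=O)[C@]2(COC(=O)[C@H]3C[C@@H](CC[C@H]32)C(C)C(=O)N(C)OC)[C@@H]1CO[Si](c4ccccc4)(c4ccccc4)C(C)(C)C
F7 | step 19 | ring D closed 16-H 15-ketone (C16 epimers) | CC1(C)C=CC(=O)[C@]2(COC(=O)[C@@]34C[C@@H](CC[C@H]32)C(C)C4=O)[C@@H]1CO[Si](c5ccccc5)(c5ccccc5)C(C)(C)C
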